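All constants are made up.

Whatever happens in this flask, free catalyst, dormant form, spent catalyst A and spent catalyst B add up to the catalyst charged.

    starting material + free catalyst → spent catalyst B (k1 = 0.28 M⁻¹ min⁻¹)
    starting material + dissolved gas + free catalyst → free catalyst + product (k2 = 8700 M⁻² min⁻¹)
    gas phase ⇌ dissolved gas, rate k3*(csat - [dissolved gas]) (k3 = 0.11 min⁻¹, csat = 21 mM)
    free catalyst + impurity → spent catalyst A (k4 = 8300 M⁻¹ min⁻¹)
    free catalyst ⇌ dormant form (K5 = 1.3, k5 = 0.037 min⁻¹)

starting material 0.10 M; gas phase 21 mM (held); free catalyst 0.69 mM; impurity 0.62 mM; time 4.0 h

- at the start none of the gas is dissolved
- run time (flask): 4.0 h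

- gamma: doubling the saturation concentration of gas phase, all else as stated
- zeta: doubling the amount of free catalyst, all else as stated
- delta: doubling the transfer coefficient of step 3, all else as stated

1. amount of product at 4.0 h, in percent of the starting material charged
2. the change that raises the amount of product at 4.0 h, in percent of the starting material charged most ("none" if none brings more than 2 percentage points) (gamma / zeta / delta / none)
3. amount of product at 4.0 h, in percent of the starting material charged, after gamma

I first ask who takes the free catalyst. The impurity takes it at 5.15 min⁻¹ per unit of catalyst, against 0.0280 min⁻¹ for the starting material, so I book the impurity's charge as spent catalyst A and leave a surplus of 0.0700 mM. Product and spent catalyst B then form in the ratio k2·c(dissolved gas)/k1, in which the starting material cancels, so at saturation the turnover number is 652. Surplus times turnover number, over the starting material charged, gives 45.7 %; this is the catalyst capacity, the share of the charge the surplus can turn over at saturation before it is spent.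

The opposite outcome, starting material used up with catalyst still alive, needs a capacity above 100 %, and this flask stands at 45.7 %. Time comes next: shared with the dormant form and with the starting material at its charge, the surplus halves in about 56.9 min, shorter than the run.

The gas starts at zero, and the whole surplus, if free, draws on it at a pseudo-first-order 0.0609 min⁻¹ against a transfer of 0.11 min⁻¹, so I reckon c(dissolved gas) near 64.4 % of saturation while the surplus is at its fullest. Taking that early share for the whole run, which is a rough step, I commit to about 29.4 % under a ceiling of 45.7 %. Gamma doubles both, to about 58.8 %. Zeta lifts the capacity to 496 %, so I choose zeta; delta leaves the capacity as it is.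

The forecast gives 28 %, zeta and 51 %, on the ground that “product is capped at roughly the catalyst left times a turnover number proportional to dissolved gas”.

The flask gives 27.7 %, and 52.1 % after gamma, below my figure; zeta is best, with a gain of 72 percentage points. After 40.0 h this flask holds 32.5 % of product, below its capacity, with 67.4 % of starting material left and free catalyst at 0 %. The neighbour with 0.0012 M of free catalyst has a capacity of 378 %. That neighbour gives 97.9 % at 4.00 h, with 1.77 % of starting material left and free catalyst still at 8.52 % of its charge.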